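A lifetime of 62.2 s is what the starting material shows in the dawn run between 60.0 s and 120 s, where the running lifetime is the time between two readings divided by the natural log of the ratio of c(starting material) at them, the reciprocal of a running pseudo-first-order constant.

common to all: starting material 0.50 mM (in portions, 3)
- dawn: reagent 5 equiv; the very flask that is asked about, followed so far; portions every 4.0 s
- flask: reagent 5.00 equiv; the portions of starting material follow each other after 4.0 s, the first at the start; time 4.0 min

- dawn (time / s: starting material / %, target / %): 10.0: 83.5, 16.5; 20.0: 63.5, 36.6; 30.0: 50.6, 49.3; 60.0: 27.3, 72.3; 120: 10.4, 89.0

(readings scatter by 0.5 percentage points)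

- the species in which most of what was charged as starting material, at 4.0 min sits (target / starting material)
- the largest share itself, whichever of these holds it, in percent of the starting material charged



The dawn run is the very flask asked about, and its last portion is in at 8.00 s, so the windows I use lie after the dosing. The window from 30.0 s to 60.0 s reads 48.6 s, so the later lifetime is longer, and between the window middles the lifetime, set against run time, rises with a slope of 0.301, a pure number read from the dawn run, which I call the stretch.

My first way holds the lifetime at 62.2 s from the reading at 120 s, where 10.4% starting material stands, and leaves 1.51% at 4.0 min, so target is 98.5%, counting the rest as target because the balance at 120 s reads 99.4%. My second way lets the stretch go on in a straight line, from 71.2 s at 120 s to 107 s at 4.0 min, so the fraction left is the ratio of these lifetimes raised to one over the stretch, which gives 2.66% starting material and 97.3% target. They part by 1.2 percentage points, and the first way cheats, because it holds a mean from around 90.0 s that is shorter than the line at 4.0 min, so I commit to the second.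

The forecast puts target at 94.5%, within 91% to 97%, lower than my figure, on this ground: “Something slows the reaction”. The flask at 4.0 min gives target at 97.1%, with starting material at 2.86%.

    starting material + reagent → target, rate k1*[starting material]*[reagent]^0.5 (k = 0.675 L⁰·⁵ mol⁻⁰·⁵ s⁻¹)
    2 reagent → homo dimer (k = 6.65 L mol⁻¹ s⁻¹)

At 0.308 min this flask's reagent goes to homo dimer 3.2 times as fast as to target, and at 4.00 min 4.4 times as fast, with 8.64% of its charge left. Between 120 s and 4.0 min the lifetime now reads 93.0 s, against 89.3 s on the stretch line at that window's middle. Carried on from 2.86%, the stretch gives 0.282% starting material in the same flask read at 10 min, more than the 0.16% it holds.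

The numbers in the tables were computed from invented constants, and the scatter is random.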